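## The problem

The target 21 is a C20 gibberellin, 2β,13-dihydroxygibberell-16-ene-7,19-dioic acid 19,20-lactone. Cyclohexane ring A and cyclopentane ring B are fused at C5–C10, ring B shares C8 and C9 with the bicyclo[3.2.1]octane formed by rings C and D, and a δ-lactone (C19–O–C20) bridges C4 and C10 across the α-face of ring A (α is the face carrying C19, β the face of the C18 methyl and H-5). Eight stereocentres must be correct (C2, C4, C5, C6, C8, C9, C10, C13); C4, C8 and C10 are quaternary, C13 is a bridgehead tertiary carbinol, and C4 and C10 carry 1,3-diaxial carbon substituents tied by the lactone. The C8/C9/C13 array is locked in the bridged system and cannot be corrected late, whereas C10 can be derived from a resident centre on ring A and the equatorial 2β-hydroxyl can be set last under control of the lactone bridge. The 13-hydroxy-16-methylene unit rearranges in strong acid and is the most reactive alkene towards boranes, OsO4 and peracids; the lactone and the C7 carboxyl limit hydrides and organometallics; 3-oxygenated ring A precursors aromatise in hot acid. The enabling feature is that quaternary C10 carries an oxygenated one-carbon group (C20–O) and lies 1,3 to oxygenated C2. With the oxygen on C2α and an alkene at C1=C10, a carbanion on an O–CH2 group can hand C20, with its oxygen, to the α-face of C10 in a [2,3] shift, after which the 1,3-diaxial C19 acid closes the lactone. The 20-nor array this needs (C2α–O, C1=C10, free C19 carboxyl, 13-OH, rings B–D complete) is the isolactone form of gibberellic acid (1), a bulk fermentation product, so the task becomes a reworking of ring A of 1.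

## Retrosynthesis

**C16=C17 and the C7 acid (21 ⇒ 20 ⇒ 19).** The exocyclic methylene is removed first, because it would out-compete any ring A alkene in the hydroboration planned below. Cutting C16=C17 gives the norketone 19 through the methyl ester 20. Chemoselective hydration of C1=C2 beside an intact 16-ene has no structural basis, so masking is preferred. The forward steps need a non-basic methylenation of an α-ketol and a final ester saponification that the lactone survives by opening and re-closing.

**The C2 carbinol (19 ⇒ 18 ⇒ 17).** The C2–O bond is cut back to the C1=C2 alkene of 17, with C16 as a ketal and O13 as a MOM ether in 18. The alkene is what the key step leaves behind, so no extra functional group is needed. Reduction of a C2 ketone would instead require hydride to pass the two axial bridge carbons to give the equatorial alcohol. The forward hydroboration must put boron on C2 rather than the neopentyl C1 and must come from the β-face.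

**C10–C20 and the lactone (17 ⇒ 16 ⇒ 13).** The lactone C–O bond and the C10–C20 bond are cut, and the oxygen of C20 is reconnected to C2, giving the allylic stannylmethyl ether 13 with a C1=C10 alkene. Against conjugate addition of a one-carbon nucleophile to a ring A enone, this cut brings the oxygen along at the right oxidation level and transfers the C2 configuration to C10 stereospecifically. The precursor has lost the quaternary stereocentre, one ring and one carbon. The forward reaction must generate an α-alkoxy carbanion beside two carboxyl groups, so these are carried as carboxylate salts, O13 is capped and C16 is a ketal.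

**The ether and the hydroxy acid (13 ⇒ 11 ⇒ 10).** The O–CH2Sn bond is cut to the iodide 12 and the 2α-hydroxy dicarboxylate 11, which is the hydrolysed form of the 19,2α-lactone 10. A C19 ester cannot be used here: the cis-1,3 alkoxide would close the lactone before it is alkylated. So 11 is kept as its dipotassium salt and alkylated as such.

**Ring A of the isolactone (10 ⇒ 9 ⇒ 8 ⇒ 7 ⇒ 5).** The MOM group is removed (9) and a 3β-hydroxyl is added back (8, 7). The C2–O bond of 7 is then cut and the oxygen reconnected to C10, which gives the 3β-hydroxy-1-ene 19,10-lactone 5. This allylic lactone transposition needs the 3β-hydroxyl as internal nucleophile, so deoxygenation at C3 has to follow it. The transposition places the oxygen on C2α because C19 can reach no other face.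

**Ring D masking and the starting material (5 ⇒ 3 ⇒ 2 ⇒ 1).** The ketal is cut to ethylene glycol (4) and the norketone 3, and 3 to the methyl ester 2 of gibberellic acid (1). Cleavage of C16=C17 is placed here because the only other alkene of 2 (C1=C2) is deactivated by two allylic C–O bonds. The purchased materials are 1, 4 and 12.

## Roads not taken

**Alternative 1:** The cut runs through C8–C9 and C13–C14 and removes rings B and C together. The trienone A1 is a ring A lactone with an (E,E)-silyloxydiene on C10 and a 2-methylene-4-bromopent-4-enoyl group on C5. Heating it would give the intramolecular Diels–Alder adduct A2, with cyclopentanone ring B, cyclohexene ring C and a 2-bromoallyl arm on quaternary C8 for ring D.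
- Merits: two rings, C8 and C9 in one reagent-free step; a convergent, fully de novo assembly open to analogues in rings C and D.
- Weak points: A1 already holds the C4/C10 diaxial quaternary pair, C2 and C5, which would have to be built enantioselectively without rings B–D. The diene hangs on a quaternary carbon and the dienophile is a 1,1-disubstituted enone, so endo/exo and facial selectivity rest on conformational argument only. A2 is still far from 21: the C6 ketone must become C6–H bearing C7 in the right configuration, C13 must be oxidised, ring D closed, and C11=C12 reduced beside the new methylene.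
- Comparison: this road is better in independence from a natural-product feedstock and in convergence. The chosen plan sets against it rings B–D and six stereocentres taken intact from 1, a stereospecific key step and 15 steps in all.

**Alternative 2:** The cut is C8–C15 of ring D. The diazoketone A3 (diazoacetyl and silyloxy groups on C13, tertiary C8–H) would be treated with Rh2(OAc)4. The carbenoid at C15 inserts into C8–H with retention and gives the bridged cyclopentanone A4, the 16-oxo-17-nor skeleton with 13-O-silyl, 2-acetate and 7-methyl ester.
- Merits: 1,5-insertion into a tertiary C–H bond is dependable, C13 and its oxygen can come from quinic acid, and A4 needs only methylenation and deprotection. That endgame is shorter than the five steps that follow the key step of the chosen route.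
- Weak points: C11–H2 is also 1,5 to the carbenoid (through C12), so site selectivity must be won. C8–H must be cis-diaxial to the diazoacetyl group. A3 contains rings A–C, the lactone and seven stereocentres, so the key step ends a long linear sequence to which quinic acid contributes one ring and one stereocentre.
- Comparison: as a single transformation the insertion is at least as reliable as the [2,3] shift. The chosen plan sets against it an early key step on abundant material and no need to build ring D.

**Alternative 3:** The cut is C15–C16. The iodide A5 (iodomethyl on C8, ethynyl carbinol at C13) would be treated with Bu3SnH. The primary C15 radical closes 5-exo-dig on the inner alkyne carbon and leaves the exocyclic methylene, giving A6, the 2-acetate methyl ester of the target.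
- Merits: ring D and the C16=C17 methylene arrive together under neutral conditions that suit the acid-sensitive carbinol, and only hydrolysis separates A6 from 21. Here this road is clearly better than the chosen one, which spends four steps (2, 3, 13, 14) on masking and restoring C16=C17.
- Weak points: the neopentyl iodide on quaternary C8 and the C13 ethynyl carbinol, with the alkyne cis to it, must be installed with control on a complete A/B/C lactone. The vinyl radical can abstract hydrogen intramolecularly. All other rings and stereocentres must again be in place first.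
- Comparison: the endgame is the best of the four roads. The chosen plan sets against it the supply of rings B–D from 1 and the stereospecific creation of C10.

Key step: step 10

Assumption: gibberellic acid (1), the fermentation product sold in bulk as a plant growth regulator, is taken as a commercial chiral-pool starting material; it supplies rings B–D and six stereocentres, while C20, the C10 quaternary centre, the lactone and the C2 carbinol are built in the route.

## Steps

Step 1
Reactants: 1 gibberellic acid
Product: 2 gibberellic acid methyl ester
Conditions: TMSCHN2, MeOH–PhMe, 0 °C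
Reagents that add atoms: (trimethylsilyl)diazomethane, C[Si](C)(C)C=[N+]=[N-]
Why: O-Methylation of the carboxylic acid by a diazoalkane under neutral conditions; the acid- and base-sensitive ring A lactone and both hydroxyls are untouched and no stereocentre is involved.

Step 2
Reactants: 2 gibberellic acid methyl ester
Product: 3 16-oxo-17-nor-gibberellic acid methyl ester
Conditions: OsO4 (2 mol%), NaIO4, 2,6-lutidine, dioxane–H2O, rt
Reagents that add atoms: sodium periodate, [Na+].[O-]I(=O)(=O)=O
Why: Lemieux–Johnson cleavage; OsO4 should add to the unhindered 1,1-disubstituted C16=C17 in preference to C1=C2, which is deactivated by two allylic C–O bonds, and periodate cleaves the diol to the C16 ketone.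

Step 3
Reactants: 3 16-oxo-17-nor-gibberellic acid methyl ester; 4 ethylene glycol
Product: 5 16,16-ethylenedioxy-17-nor-gibberellic acid methyl ester
Conditions: HC(OMe)3, TsOH·H2O (cat.), CH2Cl2, rt
Reagents that add atoms: none
Why: Acid-catalysed ketalisation driven by orthoformate as water scavenger; anhydrous catalytic acid at room temperature should spare the allylic lactone, whose aromatisation needs aqueous acid and heat. The ketal protects C16 from base (α-ketol shift), organolithium and borane.

Step 4
Reactants: 5 16,16-ethylenedioxy-17-nor-gibberellic acid methyl ester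
Product: 7 isolactone methyl ester (19,2α-lactone; 1(10)-ene; 3β,13-diol; C16 ketal), via potassium epoxy carboxylate 6 (not isolated)
Conditions: K2CO3, MeOH–H2O (1:1), rt
Reagents that add atoms: none
Why: Base-induced allylic lactone transposition known for 3β-hydroxy-1-ene 19,10-lactone gibberellins: the 3β-alkoxide displaces the C10 carboxylate in an anti SN2′ reaction (epoxide 6) and the carboxylate reopens the allylic epoxide at C2. C2 is set α because C19 can reach only that face, and the 3β-hydroxyl is restored.

Step 5
Reactants: 7 isolactone methyl ester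
Product: 8 3-O-(phenoxythiocarbonyl) isolactone methyl ester
Conditions: PhOC(S)Cl, pyridine, DMAP (cat.), CH2Cl2, 0 °C → rt
Reagents that add atoms: O-phenyl chlorothionoformate, S=C(Cl)Oc1ccccc1
Why: Acylation of the secondary 3β-hydroxyl (first half of a Barton–McCombie deoxygenation); the bridgehead tertiary 13-OH beside the ketal is too hindered to react, and amine base avoids alkoxide-induced reversal to the epoxide.

Step 6
Reactants: 8 3-O-(phenoxythiocarbonyl) isolactone methyl ester
Product: 9 3-deoxy isolactone methyl ester (19,2α-lactone; 1(10)-ene; 13-OH; C16 ketal)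
Conditions: Bu3SnH, AIBN (cat.), PhMe, 90 °C
Reagents that add atoms: none
Why: Barton–McCombie radical deoxygenation; the secondary C3 radical is reduced by Bu3SnH much faster than β-scission of the C2 acyloxy bond could occur, and C3 ceases to be a stereocentre.

Step 7
Reactants: 9 3-deoxy isolactone methyl ester
Product: 10 13-O-methoxymethyl 3-deoxy isolactone methyl ester
Conditions: MOMCl, i-Pr2NEt, Bu4NI (cat.), ClCH2CH2Cl, 50 °C
Reagents that add atoms: chloromethyl methyl ether, COCCl
Why: Alkylation of the tertiary alcohol by the iodomethyl ether formed in situ; MOM is stable to hydroxide, KH, n-BuLi and borane and is removed with the ketal in step 13. It removes one anionic site and a second alkylation site from steps 9 and 10.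

Step 8
Reactants: 10 13-O-methoxymethyl 3-deoxy isolactone methyl ester
Product: 11 dipotassium 2α-hydroxy-13-(methoxymethoxy)-16,16-ethylenedioxy-17,20-dinorgibberell-1(10)-ene-7,19-dioate
Conditions: KOH (2.2 equiv), MeOH–H2O, reflux; evaporate; PhMe azeotrope
Reagents that add atoms: potassium hydroxide, [K+].[OH-]
Why: Saponification opens the bridged γ-lactone and hydrolyses the C7 ester; the product is kept as the salt because the free 2α-hydroxy acid would relactonise. C6 should hold its configuration, since the carboxyl trans to C4 on ring B is the more stable arrangement.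

Step 9
Reactants: 11 dipotassium 2α-hydroxy dicarboxylate; 12 tributyl(iodomethyl)stannane
Product: 13 2α-[(tributylstannyl)methoxy]-13-(methoxymethoxy)-16,16-ethylenedioxy-17,20-dinorgibberell-1(10)-ene-7,19-dioic acid
Conditions: KH, 18-crown-6, THF, 0 °C; Bu3SnCH2I, 0 °C → rt; AcOH to pH 5
Reagents that add atoms: none
Why: Williamson etherification of the potassium alkoxide with the iodomethylstannane, the standard entry to Still–Wittig substrates; the alkoxide is far more nucleophilic than the two hindered carboxylates, and with C19 as carboxylate it cannot re-close the lactone. C2 keeps its α configuration because only the O–H bond reacts.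

Step 10
Reactants: 13 2α-[(tributylstannyl)methoxy] diacid
Product: 16 13-(methoxymethoxy)-16,16-ethylenedioxy-17-norgibberell-1-ene-7,19-dioic acid 19,20-lactone, via lithiomethyl ether disodium salt 14 (not isolated), via C20 hydroxy diacid 15 (not isolated)
Conditions: NaH, THF–HMPA, 0 °C; n-BuLi, −78 → −30 °C; aq. HCl to pH 3, rt
Reagents that add atoms: none
Why: NaH first converts both carboxyl groups into carboxylates, so that n-BuLi meets no acidic proton and no electrophilic carbonyl and attacks tin; tin–lithium exchange gives the α-alkoxymethyllithium 14 and Bu4Sn. 14 undergoes the Still–Wittig [2,3]-sigmatropic shift, whose closest known relatives are the rearrangements of (cyclohexenyloxy)methylstannanes to quaternary hydroxymethyl compounds: in a five-membered envelope transition state C20 bonds to C10 while the C2–O bond breaks and the alkene moves to C1=C2, so the oxygen ends on C20. The shift itself closes no ring; the lactone closes on acidification by 6-exo-trig acyl substitution of the C20 hydroxyl of 15 on the C19 acid. The new quaternary stereocentre C10 is controlled by C2: the shift is suprafacial, so the 2α-oxygen delivers C20 to the α-face of C10, the face carrying C19. The same 1,3-diaxial placement makes lactonisation spontaneous, while the C7 acid on the opposite face of ring B cannot compete. The step needs [2,3] over [1,2] migration and over protonation of the carbanion; low temperature, the pseudo-axial C2–O bond aligned with the π-system and the absence of any proton source after salt formation should secure this. It also needs exchange at tin to beat addition of n-BuLi to carbon, which the carboxylate, ketal and MOM spectators ensure.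

Step 11
Reactants: 16 19,20-lactone 7-acid
Product: 17 methyl 13-(methoxymethoxy)-16,16-ethylenedioxy-17-norgibberell-1-ene-7,19-dioate 19,20-lactone
Conditions: TMSCHN2, MeOH–PhMe, 0 °C
Reagents that add atoms: (trimethylsilyl)diazomethane, C[Si](C)(C)C=[N+]=[N-]
Why: Neutral O-methylation of the C7 acid, which borane would otherwise reduce in the next step; lactone, ketal and MOM ether are inert.

Step 12
Reactants: 17 19,20-lactone 1-ene methyl ester
Product: 18 methyl 2β-hydroxy-13-(methoxymethoxy)-16,16-ethylenedioxy-17-norgibberellane-7,19-dioate 19,20-lactone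
Conditions: BH3·THF, THF, 0 °C → rt; then 30% H2O2, aq. NaOH, 0 °C
Reagents that add atoms: hydrogen peroxide, OO
Why: Hydroboration–oxidation; B–H adds syn from the β-face because the lactone bridge (C20 on C10, C19 on C4) covers the α-face, and boron should go to C2 because C1 is neopentyl to quaternary C10 and crowded by ring C. Oxidation with retention gives the equatorial 2β-alcohol; ester and lactone are reduced far more slowly than the alkene reacts.

Step 13
Reactants: 18 2β-alcohol
Product: 19 methyl 2β,13-dihydroxy-16-oxo-17-norgibberellane-7,19-dioate 19,20-lactone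
Conditions: 3 M aq. HCl–THF (1:1), 45 °C
Reagents that add atoms: water, O
Why: Acid hydrolysis removes the dioxolane and the MOM acetal in one operation; lactone, hindered methyl ester and secondary alcohol tolerate aqueous acid, the bridgehead carbinol cannot ionise, and with no alkene present no acid-induced C/D rearrangement is possible.

Step 14
Reactants: 19 norketone diol
Product: 20 target methyl ester (methyl 2β,13-dihydroxygibberell-16-ene-7,19-dioate 19,20-lactone)
Conditions: Zn, CH2Br2, TiCl4, THF–CH2Cl2, 0 °C → rt
Reagents that add atoms: dibromomethane, BrCBr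
Why: Takai–Lombardo methylenation; the non-basic gem-dimetallic reagent should convert the hindered ketone to the methylene without α-ketol rearrangement and without touching ester or lactone, the free hydroxyls only consuming reagent.

Step 15
Reactants: 20 target methyl ester
Product: 21 target gibberellin (2β,13-dihydroxygibberell-16-ene-7,19-dioic acid 19,20-lactone)
Conditions: KOH, MeOH–H2O, reflux; then aq. HCl to pH 3, 0 °C → rt
Reagents that add atoms: potassium hydroxide, [K+].[OH-]
Why: Saponification of the hindered C7 ester; the lactone opens reversibly and re-closes on acidification because C20–OH and the C19 acid are 1,3-diaxial, and cold acidification to pH 3 avoids rearrangement of the 13-hydroxy-16-ene.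

## Compound list

1 | gibberellic acid (3β,13-dihydroxy-20-norgibberella-1,16-diene-7,19-dioic acid 19,10-lactone) | C=C1C[C@]23C[C@@]1(O)CC[C@H]2[C@@]12C=C[C@H](O)[C@@](C)(C(=O)O1)[C@H]2[C@@H]3C(=O)O | starting material
2 | gibberellic acid methyl ester | C=C1C[C@]23C[C@@]1(O)CC[C@H]2[C@@]12C=C[C@H](O)[C@@](C)(C(=O)O1)[C@H]2[C@@H]3C(=O)OC | intermediate
3 | 16-oxo-17-nor-gibberellic acid methyl ester | O=C1C[C@]23C[C@@]1(O)CC[C@H]2[C@@]12C=C[C@H](O)[C@@](C)(C(=O)O1)[C@H]2[C@@H]3C(=O)OC | intermediate
4 | ethylene glycol | OCCO | starting material
5 | 16,16-ethylenedioxy-17-nor-gibberellic acid methyl ester | O1CCOC12C[C@]34C[C@@]2(O)CC[C@H]3[C@@]12C=C[C@H](O)[C@@](C)(C(=O)O1)[C@H]2[C@@H]4C(=O)OC | intermediate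
6 | potassium 2β,3β-epoxy-13-hydroxy-16,16-ethylenedioxy-17,20-dinorgibberell-1(10)-ene-7,19-dioate 7-methyl ester | O1CCOC12C[C@]34C[C@@]2(O)CC[C@H]3C1=C[C@@H]2O[C@@H]2[C@@](C)(C(=O)[O-])[C@H]1[C@@H]4C(=O)OC.[K+] | intermediate (not isolated)
7 | methyl 3β,13-dihydroxy-16,16-ethylenedioxy-17,20-dinorgibberell-1(10)-ene-7,19-dioate 19,2α-lactone (isolactone) | O1CCOC12C[C@]34C[C@@]2(O)CC[C@H]3C1=C[C@@H]2[C@H](O)[C@@](C)(C(=O)O2)[C@H]1[C@@H]4C(=O)OC | intermediate
8 | 3β-O-(phenoxythiocarbonyl) derivative of 7 | O1CCOC12C[C@]34C[C@@]2(O)CC[C@H]3C1=C[C@@H]2[C@H](OC(=S)Oc5ccccc5)[C@@](C)(C(=O)O2)[C@H]1[C@@H]4C(=O)OC | intermediate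
9 | methyl 13-hydroxy-16,16-ethylenedioxy-17,20-dinorgibberell-1(10)-ene-7,19-dioate 19,2α-lactone | O1CCOC12C[C@]34C[C@@]2(O)CC[C@H]3C1=C[C@@H]2C[C@@](C)(C(=O)O2)[C@H]1[C@@H]4C(=O)OC | intermediate
10 | 13-O-methoxymethyl ether of 9 | O1CCOC12C[C@]34C[C@@]2(OCOC)CC[C@H]3C1=C[C@@H]2C[C@@](C)(C(=O)O2)[C@H]1[C@@H]4C(=O)OC | intermediate
11 | dipotassium 2α-hydroxy-13-(methoxymethoxy)-16,16-ethylenedioxy-17,20-dinorgibberell-1(10)-ene-7,19-dioate | O1CCOC12C[C@]34C[C@@]2(OCOC)CC[C@H]3C1=C[C@@H](O)C[C@@](C)(C(=O)[O-])[C@H]1[C@@H]4C(=O)[O-].[K+].[K+] | intermediate
12 | tributyl(iodomethyl)stannane | CCCC[Sn](CCCC)(CCCC)CI | starting material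
13 | 2α-[(tributylstannyl)methoxy]-13-(methoxymethoxy)-16,16-ethylenedioxy-17,20-dinorgibberell-1(10)-ene-7,19-dioic acid | O1CCOC12C[C@]34C[C@@]2(OCOC)CC[C@H]3C1=C[C@@H](OC[Sn](CCCC)(CCCC)CCCC)C[C@@](C)(C(=O)O)[C@H]1[C@@H]4C(=O)O | intermediate
14 | disodium 2α-(lithiomethoxy)-13-(methoxymethoxy)-16,16-ethylenedioxy-17,20-dinorgibberell-1(10)-ene-7,19-dioate | O1CCOC12C[C@]34C[C@@]2(OCOC)CC[C@H]3C1=C[C@@H](OC[Li])C[C@@](C)(C(=O)[O-])[C@H]1[C@@H]4C(=O)[O-].[Na+].[Na+] | intermediate (not isolated)
15 | 20-hydroxy-13-(methoxymethoxy)-16,16-ethylenedioxy-17-norgibberell-1-ene-7,19-dioic acid | O1CCOC12C[C@]34C[C@@]2(OCOC)CC[C@H]3[C@]1(CO)C=CC[C@@](C)(C(=O)O)[C@H]1[C@@H]4C(=O)O | intermediate (not isolated)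
16 | 13-(methoxymethoxy)-16,16-ethylenedioxy-17-norgibberell-1-ene-7,19-dioic acid 19,20-lactone | O1CCOC12C[C@]34C[C@@]2(OCOC)CC[C@H]3[C@]35COC(=O)[C@](C)(CC=C3)[C@H]5[C@@H]4C(=O)O | intermediate
17 | methyl ester of 16 | O1CCOC12C[C@]34C[C@@]2(OCOC)CC[C@H]3[C@]35COC(=O)[C@](C)(CC=C3)[C@H]5[C@@H]4C(=O)OC | intermediate
18 | methyl 2β-hydroxy-13-(methoxymethoxy)-16,16-ethylenedioxy-17-norgibberellane-7,19-dioate 19,20-lactone | O1CCOC12C[C@]34C[C@@]2(OCOC)CC[C@H]3[C@]35COC(=O)[C@](C)(C[C@@H](O)C3)[C@H]5[C@@H]4C(=O)OC | intermediate
19 | methyl 2β,13-dihydroxy-16-oxo-17-norgibberellane-7,19-dioate 19,20-lactone | O=C1C[C@]23C[C@@]1(O)CC[C@H]2[C@]12COC(=O)[C@](C)(C[C@@H](O)C1)[C@H]2[C@@H]3C(=O)OC | intermediate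
20 | methyl ester of the target (methyl 2β,13-dihydroxygibberell-16-ene-7,19-dioate 19,20-lactone) | C=C1C[C@]23C[C@@]1(O)CC[C@H]2[C@]12COC(=O)[C@](C)(C[C@@H](O)C1)[C@H]2[C@@H]3C(=O)OC | intermediate
21 | target gibberellin (2β,13-dihydroxygibberell-16-ene-7,19-dioic acid 19,20-lactone) | C=C1C[C@]23C[C@@]1(O)CC[C@H]2[C@]12COC(=O)[C@](C)(C[C@@H](O)C1)[C@H]2[C@@H]3C(=O)O | target

## Step count and least certain steps

Total step count: 15. Longest linear sequence: 15 steps (1 → 21).

**Step 10 (key step).** The most likely failure is slow or incomplete tin–lithium exchange in the aggregated, sparingly soluble dicarboxylate. That would leave time for quenching of the carbanion, for [1,2] migration on warming, or for addition of the carbanion to the neighbouring C19 carboxylate. Fallback: starting from 11, the alkoxide is alkylated with chloromethyl phenyl sulfide (KH, NaI, 18-crown-6) to give the 2α-(phenylthiomethoxy) diacid F1. Its disodium salt is treated with lithium 4,4′-di-tert-butylbiphenylide in THF at −78 °C. Reductive cleavage of the C–S bond generates the same carbanion 14 by electron transfer, without alkyllithium or tin, and rearrangement and acidic work-up return to the route at 16.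

**Step 9.** The tri-anionic species may be poorly soluble and the C7 carboxylate may be alkylated in competition, so that ether formation stalls or gives stannylmethyl esters. Fallback: starting from 10, one equivalent of KOH in THF–H2O at rt opens only the strained lactone and gives the monopotassium 2α-hydroxy 19-carboxylate 7-methyl ester F2. Its alkoxide (KH, 18-crown-6) is alkylated with 12 to the 2α-[(tributylstannyl)methoxy] 19-acid 7-methyl ester F3, which carries one charge less during etherification. Saponification of the C7 ester of F3 (KOH, MeOH–H2O, reflux; pH 5) then rejoins the route at 13.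

**Step 12.** Regiocontrol may erode (boron partly on C1) because borane is small and the only bias is steric, and slow reduction of the lactone may compete if the alkene reacts sluggishly. Fallback: starting from 17, OsO4 (cat.) with N-methylmorpholine N-oxide adds from the β-face to give the 1β,2β-diol F4. TBSCl and imidazole silylate the less hindered C2 hydroxyl to give the 2β-silyl ether F5. The neopentyl C1 hydroxyl is converted into its phenyl thionocarbonate F6 and removed with Bu3SnH/AIBN to give the 2β-silyloxy compound F7. The conditions of step 13 then cleave silyl ether, MOM ether and ketal together and rejoin the route at 19.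

**Step 3.** Acid may ionise ring A (loss of the allylic 3-hydroxyl or opening of the allylic lactone, leading to aromatisation) before the hindered α-hydroxy ketone is fully ketalised. Fallback: starting from 3, acetylation (Ac2O, pyridine) gives the 3-O-acetyl norketone F8. The acetate is a poorer leaving group and inductively destabilises the ring A allyl cation. Ketalisation as in step 3 gives the 3-O-acetyl ketal F9, and K2CO3 in MeOH–H2O first removes the acetate and then effects the lactone transposition in the same flask, rejoining the route at 7.

## Further compounds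

F1 | step 10 | 2α-[(phenylthio)methoxy]-13-(methoxymethoxy)-16,16-ethylenedioxy-17,20-dinorgibberell-1(10)-ene-7,19-dioic acid | O1CCOC12C[C@]34C[C@@]2(OCOC)CC[C@H]3C1=C[C@@H](OCSc5ccccc5)C[C@@](C)(C(=O)O)[C@H]1[C@@H]4C(=O)O
F2 | step 9 | potassium 2α-hydroxy-13-(methoxymethoxy)-16,16-ethylenedioxy-7-(methoxycarbonyl)-17,20-dinorgibberell-1(10)-en-19-oate | O1CCOC12C[C@]34C[C@@]2(OCOC)CC[C@H]3C1=C[C@@H](O)C[C@@](C)(C(=O)[O-])[C@H]1[C@@H]4C(=O)OC.[K+]
F3 | step 9 | 2α-[(tributylstannyl)methoxy]-13-(methoxymethoxy)-16,16-ethylenedioxy-17,20-dinorgibberell-1(10)-ene-7,19-dioic acid 7-methyl ester | O1CCOC12C[C@]34C[C@@]2(OCOC)CC[C@H]3C1=C[C@@H](OC[Sn](CCCC)(CCCC)CCCC)C[C@@](C)(C(=O)O)[C@H]1[C@@H]4C(=O)OC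
F4 | step 12 | methyl 1β,2β-dihydroxy-13-(methoxymethoxy)-16,16-ethylenedioxy-17-norgibberellane-7,19-dioate 19,20-lactone | O1CCOC12C[C@]34C[C@@]2(OCOC)CC[C@H]3[C@]35COC(=O)[C@](C)(C[C@@H](O)[C@H]3O)[C@H]5[C@@H]4C(=O)OC
F5 | step 12 | 2β-O-(tert-butyldimethylsilyl) ether of F4 | O1CCOC12C[C@]34C[C@@]2(OCOC)CC[C@H]3[C@]35COC(=O)[C@](C)(C[C@@H](O[Si](C)(C)C(C)(C)C)[C@H]3O)[C@H]5[C@@H]4C(=O)OC
F6 | step 12 | 1β-O-(phenoxythiocarbonyl) derivative of F5 | O1CCOC12C[C@]34C[C@@]2(OCOC)CC[C@H]3[C@]35COC(=O)[C@](C)(C[C@@H](O[Si](C)(C)C(C)(C)C)[C@H]3OC(=S)Oc6ccccc6)[C@H]5[C@@H]4C(=O)OC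
F7 | step 12 | methyl 2β-(tert-butyldimethylsilyloxy)-13-(methoxymethoxy)-16,16-ethylenedioxy-17-norgibberellane-7,19-dioate 19,20-lactone | O1CCOC12C[C@]34C[C@@]2(OCOC)CC[C@H]3[C@]35COC(=O)[C@](C)(C[C@@H](O[Si](C)(C)C(C)(C)C)C3)[C@H]5[C@@H]4C(=O)OC
F8 | step 3 | 3-O-acetyl-16-oxo-17-nor-gibberellic acid methyl ester | O=C1C[C@]23C[C@@]1(O)CC[C@H]2[C@@]12C=C[C@H](OC(C)=O)[C@@](C)(C(=O)O1)[C@H]2[C@@H]3C(=O)OC
F9 | step 3 | 3-O-acetyl-16,16-ethylenedioxy-17-nor-gibberellic acid methyl ester | O1CCOC12C[C@]34C[C@@]2(O)CC[C@H]3[C@@]12C=C[C@H](OC(C)=O)[C@@](C)(C(=O)O1)[C@H]2[C@@H]4C(=O)OC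
A1 | alternative 1 | ring A lactone trienone: (E,E)-4-(tert-butyldimethylsilyloxy)buta-1,3-dienyl on C10, 2-methylene-4-bromopent-4-enoyl on C5, 2β-acetate | CC(C)(C)[Si](C)(C)O/C=C/C=C/[C@]12COC(=O)[C@](C)(C[C@@H](OC(C)=O)C1)[C@H]2C(=O)C(=C)CC(Br)=C
A2 | alternative 1 | Diels–Alder adduct: A/B/C lactone with C6 ketone, C11=C12 alkene, 13-silyloxy group and 2-bromoallyl group on C8 | C=C(Br)C[C@]12C[C@@H](O[Si](C)(C)C(C)(C)C)C=C[C@H]1[C@]13COC(=O)[C@](C)(C[C@@H](OC(C)=O)C1)[C@H]3C2=O
A3 | alternative 2 | 13-diazoacetyl-13-(trimethylsilyloxy) A/B/C lactone with tertiary C8–H, 2-acetate 7-methyl ester | [N-]=[N+]=CC(=O)[C@]1(O[Si](C)(C)C)CC[C@H]2[C@]34COC(=O)[C@](C)(C[C@@H](OC(C)=O)C3)[C@H]4[C@H](C(=O)OC)[C@H]2C1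
A4 | alternative 2 | 16-oxo-17-nor analogue of the target as its 13-O-trimethylsilyl ether 2-acetate methyl ester | O=C1C[C@]23C[C@@]1(O[Si](C)(C)C)CC[C@H]2[C@]12COC(=O)[C@](C)(C[C@@H](OC(C)=O)C1)[C@H]2[C@@H]3C(=O)OC
A5 | alternative 3 | 8-(iodomethyl)-13-ethynyl-13-hydroxy A/B/C lactone, 2-acetate 7-methyl ester | C#C[C@]1(O)CC[C@H]2[C@]34COC(=O)[C@](C)(C[C@@H](OC(C)=O)C3)[C@H]4[C@H](C(=O)OC)[C@@]2(CI)C1
A6 | alternative 3 | 2-acetate methyl ester of the target (methyl 2β-acetoxy-13-hydroxygibberell-16-ene-7,19-dioate 19,20-lactone) | C=C1C[C@]23C[C@@]1(O)CC[C@H]2[C@]12COC(=O)[C@](C)(C[C@@H](OC(C)=O)C1)[C@H]2[C@@H]3C(=O)OC
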